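# Proposed synthesis of 2-(2,4-dihydroxyphenyl)-5-hydroxy-7-methoxy-3-(3-methylbut-2-enyl)chromen-4-one (10)

## The problem

The target 10 is a flavone: a chromen-4-one (rings A and C) carrying a 2,4-dihydroxyphenyl ring B at C2 and a 3-methylbut-2-enyl (prenyl) chain at C3, with a free hydroxyl at C5 and a methyl ether at C7 on ring A. It has no stereocenter, so the task is one of connectivity and of telling four oxygen functions apart. Three phenols must end free while the C7 oxygen stays methylated, and the two ring A oxygens sit in a phloroglucinol pattern whose only built-in bias is the hydrogen bond of the 5-OH to the C4 carbonyl. The C2=C3 bond is tetrasubstituted and crowded, with an ortho-substituted aryl group next to the prenyl CH2, so the C3 substituent is best in place before ring C is closed. The prenyl olefin is the fragile group: it does not survive hydrogenolysis, strong protic or Lewis acids (tertiary cation formation and capture by the electron-rich rings) or electrophilic oxidants. This rules out benzyl and methyl ethers as phenol protection and any acidic endgame. The free resorcinol and 5-hydroxychromone units are electron-rich and should be unveiled last under neutral conditions. The enabling feature is that C5 and C8a are both ortho to C4a, the carbon that bears the C4 carbonyl, while the C7 methoxy group is meta to both. A 2,6-difluoro-4-methoxybenzoyl unit is therefore symmetrical: either fluoride can be displaced by the O1 oxygen to form O1–C8a, and the surviving fluoride sits at C5, activated by the C4 carbonyl for later exchange against oxygen.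

## Retrosynthesis

**10 from 9 (three O–allyl bonds).** The last operation should only uncover phenols. Allyl ethers are chosen because zerovalent palladium with an amine removes them under neutral conditions that leave the prenyl olefin alone. Benzyl ethers would need hydrogenolysis, methyl ethers would need Lewis acids and could not be told from the C7 methyl ether, methoxymethyl ethers would need acid, and aryl silyl ethers would not survive the fluoride and alkoxide present in the two steps before. Precursor 9, the 5,2',4'-tris(allyl) ether of 10, hides all three phenols in one kind of group, so one operation has to clear all of them.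

**9 from 8 (C5–O bond).** The C5 oxygen is traced back to fluorine. A C5 oxygen carried through the ring-forming step would need a protecting group distinct from the C7 methyl ether and would make the aroyl partner unsymmetrical. Fluorine is small, inert to enolate chemistry and, once ring C exists, ortho to the C4 carbonyl and therefore open to addition–elimination. Using allyl oxide as the nucleophile gives the same ether type as on ring B. The forward step asks that the alkoxide substitute at C5 and not add at C2 of the pyranone.

**8 from 4 and 6 through 7 (C3–C4 and O1–C8a).** This is the key disconnection. The neighbouring cuts are closure at O1–C2 from a 2-hydroxyaryl diketone and closure at C4–C4a by acylation of a phloroglucinol ether. Both make ring A the nucleophile, so they require a differentiated trioxygenated ring A and postpone either the prenyl group or the C5/C7 distinction. Cutting O1–C8a makes ring A the electrophile instead. The ketone 4 already carries the prenyl chain on the carbon that becomes C3, and the symmetrical acid chloride 6 offers two equivalent fluorides, so no regiochemical question arises. The diketone 7 is not isolated. The step splits a C24 chromone into a C16 ketone and a C8 acid chloride, forming two bonds and one ring. It asks for C-acylation over O-acylation and for ring closure through oxygen.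

**6 from 5 (C–Cl).** The acid chloride is made from 2,6-difluoro-4-methoxybenzoic acid 5 with oxalyl chloride and used crude.

**4 from 2 and 3 (Cα–CH2 bond).** The bond between the ketone α-carbon and the prenyl CH2 is cut, leading to the methyl ketone 2 and prenyl bromide 3. Friedel–Crafts acylation of a resorcinol diallyl ether with an unsaturated acid chloride would expose the olefin and the allyl ethers to a Lewis acid and raise a regiochemical question. Enolate alkylation is one step from a cheap acetophenone. The forward step asks for clean monoalkylation.

**2 from 1 (two O–allyl bonds).** Double O-allylation of commercial 2,4-dihydroxyacetophenone 1.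

## Roads not taken

**Alternative 1:** Ring A is taken apart completely (C8–C8a, C5–C6, C7–C8 and C4a–C5), leaving the pyran-4-one diazoketone A1 that already carries ring B and the prenyl chain. In the forward step, irradiation of A1 with methoxyacetylene A2 triggers a Wolff rearrangement to a vinylketene whose vinyl unit is the pyranone C5=C6 bond. Ketene–alkyne cycloaddition, four-electron opening of the cyclobutenone, six-electron electrocyclization and tautomerization on warming would then give phenol A3.
- Merits: four bonds form in one operation. The alkyne polarization places the methoxy group at C7 and the free hydroxyl at C5 without any differentiation problem. A3 is one fluoride desilylation from 10. In these respects it is better than the chosen plan, which needs a separate fluoride-to-oxygen exchange.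
- Weak points: A1 has no short preparation, since a 2-aryl-3-prenylpyranone bearing a diazoacetyl group must be built first. A2 is volatile and must be prepared and handled cold. The ketene and the photoexcited diazo compound can both be intercepted by the prenyl olefin. The electrocyclization has to engage an electron-poor, cross-conjugated pyranone double bond.
- Comparison: the chosen plan sets against it that both coupling partners are one or two steps from purchased materials, so the extra substitution step is cheap next to the synthesis of A1.

**Alternative 2:** The cut is C3–C4 and O1–C2. The symmetrical aldehyde A4 and the aryl prenyl alkyne A5 would be joined with [RhCl2(C5Me5)]2, AgSbF6 and Cu(OAc)2. Hydroxyl-directed activation of the aldehyde C–H bond by trivalent rhodium, alkyne insertion and C–O bond formation would give the chromone A6, with the second hydroxyl of A4 emerging as the free 5-OH.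
- Merits: this is the most convergent road. It needs no halogen exchange, and ring A is symmetrical so it raises no regiochemistry. On paper it is shorter after the key step than the chosen plan.
- Weak points: the insertion must place the aryl-bearing alkyne carbon on oxygen, and the ortho-alkoxy group on that aryl ring may erode the usual preference. A5 is a skipped enyne whose doubly activated CH2 can isomerize to an allene or conjugated enyne under a cationic metal and acetate at elevated temperature, and its olefin can bind the metal. The electron-rich dihydroxyaldehyde A4 faces a stoichiometric copper oxidant. The methoxymethyl ethers of A6 must be removed with acid in the presence of the prenyl olefin and freshly freed phenols.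
- Comparison: the chosen plan sets against the shorter count a regiochemistry fixed by construction (the enolate carbon is C3), no transition metal in contact with the olefin until the mild last step, and a neutral deprotection.

**Alternative 3:** The cut is C4–C4a. The (Z)-configured acid A7 would be activated with trifluoroacetic anhydride at low temperature so that the acyl carbon attacks the 3,5-dimethoxyphenoxy ring ortho to the ether oxygen, giving the 5,7-dimethoxychromone A8.
- Merits: the phloroglucinol-type ring is highly nucleophilic and both ortho positions are equivalent. No fluorinated building block is needed. The ring closure itself is probably more reliable than the substitution chemistry of the chosen plan.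
- Weak points: A8 carries two methyl ethers, and only the one at C5 may be cleaved. Chelation-controlled demethylation with BCl3 or AlCl3 is selective for that position, but these Lewis acids also cleave aryl allyl ethers and attack the prenyl olefin. In the key step the liberated trifluoroacetic acid can lactonize the γ,δ-unsaturated acid onto the prenyl olefin, or the acylium ion can be captured by it. A7 is a tetrasubstituted enol ether that needs the aryloxy group cis to the carboxyl, which is a multistep problem of alkene geometry.
- Comparison: the chosen plan builds the C5/C7 distinction in from the start as fluorine against methoxy, and never exposes the olefin to acid.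

Key step: step 4

Remark on the chemistry: 1, 3, 5, allyl bromide, allyl alcohol and THF solutions of lithium diisopropylamide, LiN(iPr)2, and LiN(SiMe3)2 are taken as purchased.

## Route

Step 1
Reactants: 1 2,4-dihydroxyacetophenone
Product: 2 1-[2,4-bis(allyloxy)phenyl]ethanone
Conditions: allyl bromide (2.5 equiv), K2CO3, DMF, 60 °C
Reagents that add atoms: allyl bromide, C=CCBr
Why: Williamson ether synthesis; DMF, excess halide and warming are used so that the hydrogen-bonded 2-OH is alkylated as well as the 4-OH, and the temperature is far below that of an aromatic Claisen rearrangement.

Step 2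
Reactants: 2 1-[2,4-bis(allyloxy)phenyl]ethanone, 3 prenyl bromide (1-bromo-3-methylbut-2-ene)
Product: 4 1-[2,4-bis(allyloxy)phenyl]-5-methylhex-4-en-1-one
Conditions: LiN(iPr)2 (1.05 equiv), THF, −78 °C; then 3 (1.1 equiv), −78 → 0 °C
Reagents that add atoms: none
Why: Irreversible kinetic deprotonation of the methyl ketone followed by SN2 alkylation of the lithium enolate at the primary carbon of the allylic bromide (ketone enolate alkylation); with near-stoichiometric base at low temperature the aryl allyl ethers are not deprotonated.

Step 3
Reactants: 5 2,6-difluoro-4-methoxybenzoic acid
Product: 6 2,6-difluoro-4-methoxybenzoyl chloride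
Conditions: (COCl)2, DMF (cat.), CH2Cl2, 0 °C → rt; concentrate, use crude
Reagents that add atoms: oxalyl chloride, O=C(Cl)C(Cl)=O
Why: Standard acid chloride formation through the chloroiminium species generated from DMF; all by-products are gases, so the crude chloride can be taken directly into step 4.

Step 4
Reactants: 4 1-[2,4-bis(allyloxy)phenyl]-5-methylhex-4-en-1-one, 6 2,6-difluoro-4-methoxybenzoyl chloride
Product: 8 2-[2,4-bis(allyloxy)phenyl]-5-fluoro-7-methoxy-3-(3-methylbut-2-enyl)chromen-4-one, via 2-prenyl-1,3-diketone 7 (not isolated)
Conditions: LiN(SiMe3)2 (2.5 equiv), THF, −78 °C; then 6, −78 °C → rt; then 60 °C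
Reagents that add atoms: none
Why: The lithium enolate of 4, whose nucleophilic carbon already bears the prenyl chain, attacks acid chloride 6 in a crossed Claisen-type C-acylation to give diketone 7 (C3–C4), which the surplus LiN(SiMe3)2 deprotonates at once so that 7 neither quenches unreacted enolate nor is acylated twice. On warming, the diketonate oxygen on the ring B side adds to the fluorine-bearing carbon ortho to the new ketone and fluoride leaves from the Meisenheimer intermediate, forming O1–C8a. The closest known reaction type is the one-pot enolate acylation and intramolecular SNAr of ketones with 2-fluorobenzoyl chlorides to give chromones. Ring C closes by a six-membered addition–elimination, formally a 6-endo-trig attack on the β-carbon of the aryl ketone, which behaves as a vinylogous acyl fluoride. No stereocenter is formed, and the stereocenter of 7 at the central carbon disappears on enolization. The step needs C-acylation over O-acylation, which the tight lithium enolate in THF and the excess base favour. It also needs closure through the ring B side oxygen only, which is enforced because attack by the central carbon or by the other oxygen would close a four-membered ring. Ring A raises no regiochemistry because the two fluorides of 6 are equivalent and the methoxy group is meta to both, and LiN(SiMe3)2 is too weak a base to touch the aryl allyl ethers.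

Step 5
Reactants: 8 2-[2,4-bis(allyloxy)phenyl]-5-fluoro-7-methoxy-3-(3-methylbut-2-enyl)chromen-4-one
Product: 9 5-(allyloxy)-2-[2,4-bis(allyloxy)phenyl]-7-methoxy-3-(3-methylbut-2-enyl)chromen-4-one
Conditions: allyl alcohol (3 equiv), NaH (2.5 equiv), THF, 0 °C; then 8, rt → 50 °C
Reagents that add atoms: allyl alcohol (as its sodium alkoxide), C=CCO
Why: Nucleophilic aromatic substitution: the C5 fluoride is ortho to the carbon bearing the C4 carbonyl, which takes up the charge of the Meisenheimer intermediate, while the C7 methoxy group and O1 are meta and do not oppose it. Any addition of alkoxide at the hindered C2 is reversible under anhydrous conditions, whereas loss of fluoride is not.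

Step 6
Reactants: 9 5-(allyloxy)-2-[2,4-bis(allyloxy)phenyl]-7-methoxy-3-(3-methylbut-2-enyl)chromen-4-one
Product: 10 2-(2,4-dihydroxyphenyl)-5-hydroxy-7-methoxy-3-(3-methylbut-2-enyl)chromen-4-one (target)
Conditions: Pd(PPh3)4 (10 mol %), morpholine (excess), THF, rt, argon
Reagents that add atoms: none
Why: Tsuji–Trost-type deallylation: zerovalent palladium ionizes each aryl allyl ether to a π-allyl complex and a phenoxide, and morpholine captures the allyl group. The C-bound prenyl chain has no leaving group and its trisubstituted olefin is inert, and the neutral to basic medium keeps the product away from acid.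

## Compound list

1 | 2,4-dihydroxyacetophenone | CC(=O)c1ccc(O)cc1O | starting material
2 | 1-[2,4-bis(allyloxy)phenyl]ethanone | CC(=O)c1ccc(OCC=C)cc1OCC=C | intermediate
3 | prenyl bromide (1-bromo-3-methylbut-2-ene) | CC(C)=CCBr | starting material
4 | 1-[2,4-bis(allyloxy)phenyl]-5-methylhex-4-en-1-one | C=CCOc1ccc(C(=O)CCC=C(C)C)c(OCC=C)c1 | intermediate
5 | 2,6-difluoro-4-methoxybenzoic acid | COc1cc(F)c(C(=O)O)c(F)c1 | starting material
6 | 2,6-difluoro-4-methoxybenzoyl chloride | COc1cc(F)c(C(Cl)=O)c(F)c1 | intermediate
7 | 1-[2,4-bis(allyloxy)phenyl]-3-(2,6-difluoro-4-methoxyphenyl)-2-(3-methylbut-2-enyl)propane-1,3-dione (racemic, present as its lithium enolate) | COc1cc(F)c(C(=O)C(CC=C(C)C)C(=O)c2ccc(OCC=C)cc2OCC=C)c(F)c1 | intermediate (not isolated)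
8 | 2-[2,4-bis(allyloxy)phenyl]-5-fluoro-7-methoxy-3-(3-methylbut-2-enyl)chromen-4-one | COc1cc(F)c2c(=O)c(CC=C(C)C)c(-c3ccc(OCC=C)cc3OCC=C)oc2c1 | intermediate
9 | 5-(allyloxy)-2-[2,4-bis(allyloxy)phenyl]-7-methoxy-3-(3-methylbut-2-enyl)chromen-4-one | COc1cc(OCC=C)c2c(=O)c(CC=C(C)C)c(-c3ccc(OCC=C)cc3OCC=C)oc2c1 | intermediate
10 | 2-(2,4-dihydroxyphenyl)-5-hydroxy-7-methoxy-3-(3-methylbut-2-enyl)chromen-4-one | COc1cc(O)c2c(=O)c(CC=C(C)C)c(-c3ccc(O)cc3O)oc2c1 | target

## Step count and risk

Total steps: 6. Longest linear sequence: 5 (steps 1, 2, 4, 5, 6 from compound 1); the acid chloride branch adds step 3.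

**Step 4 (key step).** The most likely failure is O-acylation of the α-branched enolate by the di-ortho-substituted aroyl chloride, which would give an enol ester that cannot cyclize. A second possibility is that ring closure stalls because the lithium diketonate stays chelated in the U-shaped form that holds the ring B side oxygen away from the fluoroarene.
Fallback, setting out from 4 and 6 and returning at 8: acid chloride 6 is reduced with LiAlH(OtBu)3 (THF, −78 °C) to 2,6-difluoro-4-methoxybenzaldehyde F1, which can also be bought. The lithium enolate of 4 (LiN(iPr)2, THF, −78 °C) is added to F1 to give the aldol 1-[2,4-bis(allyloxy)phenyl]-2-[(2,6-difluoro-4-methoxyphenyl)(hydroxy)methyl]-5-methylhex-4-en-1-one F2 as a diastereomer mixture. An aldehyde can only be attacked at carbon, so the O-acylation problem disappears. Dess–Martin periodinane (NaHCO3, CH2Cl2, rt) oxidizes F2 to diketone 7, now isolated, and K2CO3 in DMF at 80 °C closes ring C to 8 through the freer potassium enolate.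

**Step 5.** The pyranone carbonyl is a vinylogous ester and a weaker activator than a simple aryl ketone. Substitution at C5 may therefore be slow enough for conjugate addition of the alkoxide at C2, ring opening and cleavage of the resulting diketone to compete, especially if traces of hydroxide are present.
Fallback, setting out from 6 and 4 and returning at 9: the C5 oxygen is installed before ring C exists. Acid chloride 6 is treated with two equivalents of sodium allyl oxide in THF at 0 °C. The first equivalent gives allyl 2,6-difluoro-4-methoxybenzoate F3, which is not isolated, and the second displaces one ester-activated fluoride to give allyl 2-(allyloxy)-6-fluoro-4-methoxybenzoate F4. The allyl ester is chosen so that transesterification by the alkoxide is degenerate. Saponification (LiOH, THF–MeOH–H2O, 50 °C) gives 2-(allyloxy)-6-fluoro-4-methoxybenzoic acid F5, and oxalyl chloride with catalytic DMF gives 2-(allyloxy)-6-fluoro-4-methoxybenzoyl chloride F6. Under the conditions of step 4 the lithium enolate of 4 is acylated by F6 to 1-[2-(allyloxy)-6-fluoro-4-methoxyphenyl]-3-[2,4-bis(allyloxy)phenyl]-2-(3-methylbut-2-enyl)propane-1,3-dione F7, which closes in the same flask to 9.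

**Step 2.** Proton transfer between the product ketone and unreacted enolate during the alkylation would lead to double prenylation together with recovered 2.
Fallback, setting out from 2 and returning at 4: 2 is condensed with dimethyl carbonate (NaH, THF, reflux) to methyl 3-[2,4-bis(allyloxy)phenyl]-3-oxopropanoate F8. The stabilized enolate of F8 is mono-C-alkylated with 3 (K2CO3, acetone, reflux) to methyl 2-[2,4-bis(allyloxy)benzoyl]-5-methylhex-4-enoate F9. Saponification with dilute LiOH (THF–H2O, rt), acidification to pH 4 and warming to 50 °C then decarboxylates the keto acid to 4.

## Further compounds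

F1 | step 4 | 2,6-difluoro-4-methoxybenzaldehyde | COc1cc(F)c(C=O)c(F)c1
F2 | step 4 | 1-[2,4-bis(allyloxy)phenyl]-2-[(2,6-difluoro-4-methoxyphenyl)(hydroxy)methyl]-5-methylhex-4-en-1-one (racemic diastereomer mixture) | COc1cc(F)c(C(O)C(CC=C(C)C)C(=O)c2ccc(OCC=C)cc2OCC=C)c(F)c1
F3 | step 5 | allyl 2,6-difluoro-4-methoxybenzoate | COc1cc(F)c(C(=O)OCC=C)c(F)c1
F4 | step 5 | allyl 2-(allyloxy)-6-fluoro-4-methoxybenzoate | COc1cc(F)c(C(=O)OCC=C)c(OCC=C)c1
F5 | step 5 | 2-(allyloxy)-6-fluoro-4-methoxybenzoic acid | COc1cc(F)c(C(=O)O)c(OCC=C)c1
F6 | step 5 | 2-(allyloxy)-6-fluoro-4-methoxybenzoyl chloride | COc1cc(F)c(C(Cl)=O)c(OCC=C)c1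
F7 | step 5 | 1-[2-(allyloxy)-6-fluoro-4-methoxyphenyl]-3-[2,4-bis(allyloxy)phenyl]-2-(3-methylbut-2-enyl)propane-1,3-dione (racemic) | COc1cc(F)c(C(=O)C(CC=C(C)C)C(=O)c2ccc(OCC=C)cc2OCC=C)c(OCC=C)c1
F8 | step 2 | methyl 3-[2,4-bis(allyloxy)phenyl]-3-oxopropanoate | COC(=O)CC(=O)c1ccc(OCC=C)cc1OCC=C
F9 | step 2 | methyl 2-[2,4-bis(allyloxy)benzoyl]-5-methylhex-4-enoate (racemic) | COC(=O)C(CC=C(C)C)C(=O)c1ccc(OCC=C)cc1OCC=C
A1 | alternative 1 | 2-[2,4-bis(tert-butyldimethylsilyloxy)phenyl]-6-(2-diazoacetyl)-3-(3-methylbut-2-enyl)pyran-4-one | [N-]=[N+]=CC(=O)c1cc(=O)c(CC=C(C)C)c(-c2ccc(O[Si](C)(C)C(C)(C)C)cc2O[Si](C)(C)C(C)(C)C)o1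
A2 | alternative 1 | methoxyacetylene (methoxyethyne) | COC#C
A3 | alternative 1 | 2-[2,4-bis(tert-butyldimethylsilyloxy)phenyl]-5-hydroxy-7-methoxy-3-(3-methylbut-2-enyl)chromen-4-one | COc1cc(O)c2c(=O)c(CC=C(C)C)c(-c3ccc(O[Si](C)(C)C(C)(C)C)cc3O[Si](C)(C)C(C)(C)C)oc2c1
A4 | alternative 2 | 2,6-dihydroxy-4-methoxybenzaldehyde | COc1cc(O)c(C=O)c(O)c1
A5 | alternative 2 | 2,4-bis(methoxymethoxy)-1-(5-methylhex-4-en-1-ynyl)benzene | COCOc1ccc(C#CCC=C(C)C)c(OCOC)c1
A6 | alternative 2 | 2-[2,4-bis(methoxymethoxy)phenyl]-5-hydroxy-7-methoxy-3-(3-methylbut-2-enyl)chromen-4-one | COc1cc(O)c2c(=O)c(CC=C(C)C)c(-c3ccc(OCOC)cc3OCOC)oc2c1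
A7 | alternative 3 | (Z)-3-[2,4-bis(allyloxy)phenyl]-3-(3,5-dimethoxyphenoxy)-2-(3-methylbut-2-enyl)prop-2-enoic acid | COc1cc(OC)cc(O/C(c2ccc(OCC=C)cc2OCC=C)=C(/CC=C(C)C)C(=O)O)c1
A8 | alternative 3 | 2-[2,4-bis(allyloxy)phenyl]-5,7-dimethoxy-3-(3-methylbut-2-enyl)chromen-4-one | COc1cc(OC)c2c(=O)c(CC=C(C)C)c(-c3ccc(OCC=C)cc3OCC=C)oc2c1
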